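**Compound numbering used throughout:** 1–19 as defined in the steps and the compound list. Flavone locants (O1, C2–C8a, primed for ring B) are used for all ring atoms, also in open-chain precursors.

## The problem

Compound 19 is a flavone: benzene ring A is fused across C4a–C8a to the 4-pyranone ring C, and benzene ring B sits on C2. It has no stereocentre, so every difficulty is one of position and of telling six oxygens apart. Three oxygens are free phenols (C5, C7, C4') and three are methyl ethers (C6, C2', C5'). The C6 methoxy group, wedged between two oxygens, is the ether that Lewis acids remove first, so the phenols must be masked by groups that leave under mild protic acid alone. Ring A carries oxygen on four adjacent carbons (C5, C6, C7, C8a). If ring C is closed through a phenol oxygen, a 2,6-dioxygenated aryl ketone can close through either ortho oxygen and give the 6-methoxy or the 8-methoxy flavone, and hot strong acid interconverts the two. On the way, several groups need care: acetals that do not survive acid, an aryl bromide that is exchanged by alkyllithiums and turns a neighbouring aryllithium into an aryne on warming, a 1,3-diketone that hydroxide cleaves, and electron-rich phenols that oxidise in base. The enabling feature is that O1–C8a is an aryl ether bond ortho to the C4 carbonyl. C8a can therefore be carried as a C–Br carbon, ring A needs only three contiguous oxygens, and in a 1,3-diketone the enol oxygen on the ring B side is placed to close a six-membered ring onto C8a.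

## Retrosynthesis

**19 to 18.** The three O–CH2OCH3 bonds at C5, C7 and C4' are cut last, leading to tris(methoxymethyl) ether 18. One acetal type on all three phenols means a single treatment with dilute HCl finishes the synthesis. Benzyl ethers would add a hydrogenolysis step, and any group needing a boron or aluminium halide is excluded by the C6 methoxy group. The forward step only needs acid mild enough to leave ring C and the methyl ethers alone.

**18 to 17.** Ring C is opened at O1–C8a, giving bromo diketone 17. The neighbouring cut at O1–C2 (cyclodehydration of an o-hydroxyaryl diketone) would demand a fourth oxygen on ring A and a way of keeping it distinct from the C5 oxygen. A cut at C2–C1' would leave the chromone still to be made. With O1–C8a cut, the position of one bromine fixes the regiochemistry, and 17 has one ring fewer and a ring A with only three oxygens. The forward reaction is a copper-catalysed intramolecular O-arylation of the diketonate. It has to outrun hydrodebromination and must not cleave the diketone.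

**17 to 9 and 16.** The diketone is cut between C3 and C2, giving methyl ketone 9 and ester 16. Cutting the other C–C bond (C3–C4) would make the ring A partner a di-ortho-substituted benzoate, a poor acyl acceptor. In 9 the crowding is at the carbonyl while the reacting methyl carbon is free, and 16 has no enolisable hydrogen. The precursors are two benzenes of similar size, so the route is convergent. The forward step is a crossed Claisen condensation under conditions that spare the bromide and the acetals.

**9 to 7.** The C4–C4a bond is cut, leading to bromide 7. The two aromatic hydrogens of 7 are equivalent, and each lies between a methoxymethyl ether and the bromine, so directed metalation has only one site. The forward step needs an amide base (no bromine–lithium exchange), −78 °C throughout (aryllithium 8 loses LiBr on warming) and an acyl donor that stops at the ketone.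

**7 to 5, 2, 1 and 3.** The bromine of 7 is meta to both outer oxygens, a position electrophilic bromination of a resorcinol ether will not reach. The C–Br bond is traced back through boronate 4 to a C–H bond, since iridium-catalysed borylation selects the one C–H with no ortho neighbour. Methoxymethyl ethers are not used at this stage: the CuBr2 bromodeboronation in hot aqueous methanol releases HBr, which would strip acetals and expose an electron-rich phenol to an oxidant. Benzyl ethers would offer their own unhindered C–H bonds to the iridium catalyst. Pivalates are inert to both operations and make ring A less electron-rich, so 1 is acylated to 2, borylated with 3 and brominated to 5. The esters are then exchanged for acetals in one flask through bis-phenoxide 6. This costs one step more than protecting with acetals from the start.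

**16 to 14, 13, 12 and 10.** The aryl–CO2CH3 bond is cut to aryllithium 15 and then to bromide 14. The C–Br bond of 14 goes back to ether 13, where the position para to the acetal oxygen and ortho to a methoxy group is the most activated and least hindered. Ether 13 comes from phenol 12, and 12 from commercial aldehyde 10 by exchange of the formyl carbon for oxygen (Baeyer–Villiger oxidation); that oxygen becomes the C4' phenol. A methoxymethyl ether on ring B keeps the endgame to one step.

## Roads not taken

**Alternative 1:** Ring A is built instead of bought; the cut is at C4a–C8a and, further back, through the whole benzene ring. Heating cyclobutenone A2, methyl (2Z)-3-methoxy-3-[1-methoxy-4-oxo-2-(propan-2-yloxy)cyclobut-2-en-1-yl]prop-2-enoate, should trigger four-electron ring opening, six-electron ring closure forming C4a–C8a, and tautomerisation to salicylate A1, methyl 6-hydroxy-2,3-dimethoxy-4-(propan-2-yloxy)benzoate.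
- Merits: every ring A oxygen is placed by construction, and the C8a oxygen emerges as the only free phenol, so the 6-/8-methoxy question cannot arise. Ring C could then be closed by cyclodehydration without any metal. In this respect it is better than the chosen plan, whose ring closure competes with hydrodebromination.
- Weak points: A1 is still only ring A. The ester must be turned into the diketone, ring C closed, and the C5 methyl and C7 isopropyl ethers removed with a boron or aluminium halide, the reagent class most likely to take the C6 methoxy group as well. Making A2 needs a metalated β-methoxyacrylate and its regioselective addition to a squaric ester.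
- Comparison: the chosen plan sets against this a catalogue ring A, deprotection by protic acid only and a shorter sequence.

**Alternative 2:** The diketone is stored as an isoxazole; the cuts are at C3–C4 and at the oxygen on C2. Oxidation of aldoxime A4, (E)-4,6-bis(benzyloxy)-5-methoxy-2-(methoxymethoxy)benzaldehyde oxime, with PhI(OAc)2 in the presence of alkyne A5, 1-(benzyloxy)-4-ethynyl-2,5-dimethoxybenzene, should give by 1,3-dipolar cycloaddition the 3,5-diarylisoxazole A3.
- Merits: the C–C bond forms under neutral conditions, the regiochemistry with a terminal alkyne is dependable, and a di-ortho-substituted dipole resists dimerisation. The union is as convergent as the Claisen condensation of the chosen plan and probably more reliable.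
- Weak points: A4 needs four oxygens on ring A, with the C8a oxygen protected differently from the C5 oxygen. That is exactly the differentiation the O1–C8a cut avoids, and the 6-/8-methoxy ambiguity returns if it slips. After the cycloaddition come N–O cleavage, hydrolysis, ring closure and hydrogenolysis, four operations against two in the chosen plan. A5 needs a one-carbon homologation of an aldehyde.
- Comparison: the chosen plan sets a three-oxygen ring A and a shorter endgame against the more reliable coupling.

**Alternative 3:** Ring A is folded last from a polyketide-like chain; the cut is at C4a–C5. Pyranone A7, methyl 4-{6-[4-(benzyloxy)-2,5-dimethoxyphenyl]-4-oxo-4H-pyran-2-yl}-2-methoxy-3-oxobutanoate, treated with LiN(SiMe3)2, should cyclise from C4a onto the ester carbonyl and aromatise to A6, the 4'-benzyl ether of the target.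
- Merits: ring A needs no protecting group, C5 and C7 appear as free phenols, the C6 methoxy group is fixed by the chain, and one hydrogenolysis remains. This is the shortest endgame of all and better than the chosen plan in that respect.
- Weak points: the most acidic hydrogen of A7 is the C6 methine between ketone and ester, and its enolate switches off the ester carbonyl that C4a must attack. The second deprotonation at C8 gives an extended enolate that can react at oxygen, at C8 or at C4a. The pyranone is itself opened by hard nucleophiles, and A7 is difficult to prepare and keep.
- Comparison: the chosen plan is longer on paper, but each of its steps has a close analogue, whereas this ring closure rests on regiochemistry that nothing in the substrate secures.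

Key step: step 10

Assumptions: 1, 3 and 10 are taken as commercially available. Diketone 17 is written as the diketo tautomer although the chelated enol should predominate; this affects no step.

## Route

Step 1
Reactants: 1 2-methoxybenzene-1,3-diol
Product: 2 2-methoxy-1,3-phenylene bis(2,2-dimethylpropanoate)
Conditions: pivaloyl chloride (2.4 equiv), Et3N (3 equiv), DMAP (5 mol %), CH2Cl2, 0 °C → rt
Reagents that add atoms: pivaloyl chloride, CC(C)(C)C(=O)Cl
Why: O-acylation of a phenol under nucleophilic catalysis; the pivalates are inert to the borylation and to the hot, HBr-releasing bromination that follows, where acetals would be lost.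

Step 2
Reactants: 2 2-methoxy-1,3-phenylene bis(2,2-dimethylpropanoate); 3 bis(pinacolato)diboron
Product: 5 5-bromo-2-methoxy-1,3-phenylene bis(2,2-dimethylpropanoate), via aryl pinacol boronate 4 (not isolated)
Conditions: [Ir(OMe)(cod)]2 (1.5 mol %), 4,4'-di-tert-butyl-2,2'-bipyridine (3 mol %), 3 (1.0 equiv), THF, 80 °C; evaporate; then CuBr2 (3 equiv), MeOH/H2O 1:1, 80 °C
Reagents that add atoms: CuBr2, [Cu+2].[Br-].[Br-]
Why: Sterically controlled iridium-catalysed C–H borylation takes the only C–H without an ortho substituent (C5 of the arene, the future C8a), and copper-mediated bromodeboronation then exchanges boron for bromine; the ester-substituted ring offers no position open to electrophilic bromination by CuBr2.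

Step 3
Reactants: 5 5-bromo-2-methoxy-1,3-phenylene bis(2,2-dimethylpropanoate)
Product: 7 5-bromo-2-methoxy-1,3-bis(methoxymethoxy)benzene, via disodium bis-phenoxide 6 (not isolated)
Conditions: NaOMe (2.2 equiv), DMF, 0 °C → rt, argon; then MOMCl (2.5 equiv), 0 °C → rt
Reagents that add atoms: chloromethyl methyl ether (MOMCl), COCCl
Why: Methoxide transesterifies the aryl pivalates (phenoxide is the better leaving group), and the bis-phenoxide is alkylated in the same flask by Williamson etherification; argon protects the electron-rich phenoxide from air.

Step 4
Reactants: 7 5-bromo-2-methoxy-1,3-bis(methoxymethoxy)benzene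
Product: 9 1-[2-bromo-5-methoxy-4,6-bis(methoxymethoxy)phenyl]ethan-1-one, via aryllithium 8 (not isolated)
Conditions: LiN(i-Pr)2 (1.15 equiv), THF, −78 °C; then N-methoxy-N-methylacetamide (1.5 equiv), −78 → −20 °C; aq. NH4Cl
Reagents that add atoms: N-methoxy-N-methylacetamide, CC(=O)N(C)OC
Why: Directed ortho-metalation: the amide base does not exchange the bromine and removes the only kind of ring hydrogen, acidified by the adjacent bromine and held by the chelating acetal oxygen; the N-methoxy-N-methyl amide gives a chelated tetrahedral adduct that releases the ketone only on work-up.

Step 5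
Reactants: 10 2,5-dimethoxybenzaldehyde
Product: 12 2,5-dimethoxyphenol, via aryl formate 11 (not isolated)
Conditions: mCPBA (1.3 equiv), CH2Cl2, 0 °C → rt; Me2S to destroy excess peracid; then NaOH, MeOH/H2O, rt; HCl to pH 3
Reagents that add atoms: 3-chloroperoxybenzoic acid (mCPBA), OOC(=O)c1cccc(Cl)c1
Why: Baeyer–Villiger oxidation of an electron-rich benzaldehyde, in which the aryl group migrates to give the formate; saponification in the same flask frees the phenol.

Step 6
Reactants: 12 2,5-dimethoxyphenol
Product: 13 1,4-dimethoxy-2-(methoxymethoxy)benzene
Conditions: MOMCl (1.5 equiv), i-Pr2NEt (2 equiv), CH2Cl2, 0 °C → rt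
Reagents that add atoms: chloromethyl methyl ether (MOMCl), COCCl
Why: Standard O-alkylation of a phenol with an α-chloro ether and a hindered amine base.

Step 7
Reactants: 13 1,4-dimethoxy-2-(methoxymethoxy)benzene
Product: 14 1-bromo-2,5-dimethoxy-4-(methoxymethoxy)benzene
Conditions: NBS (1.05 equiv), MeCN, 0 °C → rt
Reagents that add atoms: N-bromosuccinimide, O=C1CCC(=O)N1Br
Why: Electrophilic aromatic bromination at the position para to the acetal oxygen and ortho to a methoxy group, the most activated and least hindered site of a 1,2,4-trialkoxybenzene; NBS in acetonitrile is neutral enough for the acetal.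

Step 8
Reactants: 14 1-bromo-2,5-dimethoxy-4-(methoxymethoxy)benzene
Product: 16 methyl 2,5-dimethoxy-4-(methoxymethoxy)benzoate, via aryllithium 15 (not isolated)
Conditions: n-BuLi (1.05 equiv), THF, −78 °C; cannulate into ClCO2Me (3 equiv), THF, −78 °C → rt
Reagents that add atoms: methyl chloroformate, COC(=O)Cl
Why: Bromine–lithium exchange at −78 °C is much faster than acetal-directed deprotonation; inverse addition of the aryllithium to excess chloroformate gives the ester and suppresses a second addition.

Step 9
Reactants: 9 1-[2-bromo-5-methoxy-4,6-bis(methoxymethoxy)phenyl]ethan-1-one; 16 methyl 2,5-dimethoxy-4-(methoxymethoxy)benzoate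
Product: 17 1-[2-bromo-5-methoxy-4,6-bis(methoxymethoxy)phenyl]-3-[2,5-dimethoxy-4-(methoxymethoxy)phenyl]propane-1,3-dione
Conditions: NaH (3 equiv), THF, 0 °C → reflux; 1 M HCl to pH 5 at 0 °C
Reagents that add atoms: none
Why: Crossed Claisen condensation of a methyl ketone enolate with a non-enolisable aryl ester, pulled forward by formation of the stabilised diketonate; the di-ortho-substituted ketone carbonyl is too hindered to self-condense.

Step 10
Reactants: 17 1-[2-bromo-5-methoxy-4,6-bis(methoxymethoxy)phenyl]-3-[2,5-dimethoxy-4-(methoxymethoxy)phenyl]propane-1,3-dione
Product: 18 2-[2,5-dimethoxy-4-(methoxymethoxy)phenyl]-6-methoxy-5,7-bis(methoxymethoxy)-4H-chromen-4-one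
Conditions: CuI (10 mol %), N,N'-dimethylethylenediamine (20 mol %), K3PO4 (2 equiv), DMF, 100 °C, argon
Reagents that add atoms: none
Why: Intramolecular Ullmann-type C–O coupling of a 1-(2-bromoaryl)-1,3-diketone, a known way to chromones and flavones. K3PO4 turns 17 into its diketonate, which binds diamine-ligated monovalent copper; oxidative addition of the C8a–Br bond gives a trivalent aryl copper enolate in a seven-membered chelate, and C–O reductive elimination releases 18 and returns monovalent copper. Ring C closes in a 6-exo mode at the aryl carbon, the C–Br bond lying outside the new six-membered ring; only the oxygen on the ring B side can span the distance to C8a, since the C4 oxygen or C3 would have to form a four-membered ring. No stereocentre is formed. The selectivity needed is O-arylation over hydrodebromination and over retro-Claisen cleavage: the chelating diketonate delivers the bromide to copper within the same molecule, and anhydrous phosphate in DMF supplies neither hydride nor hydroxide. Ring A is too electron-rich for uncatalysed substitution, so the regiochemistry rests only on where the bromine sits, and the C5 acetal never becomes a competing phenol.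

Step 11
Reactants: 18 2-[2,5-dimethoxy-4-(methoxymethoxy)phenyl]-6-methoxy-5,7-bis(methoxymethoxy)-4H-chromen-4-one
Product: 19 5,7-dihydroxy-2-(4-hydroxy-2,5-dimethoxyphenyl)-6-methoxy-4H-chromen-4-one
Conditions: 3 M HCl (aq), MeOH/THF, 50 °C
Reagents that add atoms: none
Why: Acid-catalysed acetal cleavage removes all three methoxymethyl groups at once; aryl methyl ethers are inert to dilute protic acid, and the mild conditions should avoid ring opening of the pyranone and the 6-/8-methoxy isomerisation that strong hot acid can cause.

## Compound list

1 | 2-methoxybenzene-1,3-diol (2-methoxyresorcinol) | COc1c(O)cccc1O | starting material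
2 | 2-methoxy-1,3-phenylene bis(2,2-dimethylpropanoate) | COc1c(OC(=O)C(C)(C)C)cccc1OC(=O)C(C)(C)C | intermediate
3 | bis(pinacolato)diboron | CC1(C)OB(B2OC(C)(C)C(C)(C)O2)OC1(C)C | starting material
4 | 2-methoxy-5-(4,4,5,5-tetramethyl-1,3,2-dioxaborolan-2-yl)-1,3-phenylene bis(2,2-dimethylpropanoate) | COc1c(OC(=O)C(C)(C)C)cc(B2OC(C)(C)C(C)(C)O2)cc1OC(=O)C(C)(C)C | intermediate
5 | 5-bromo-2-methoxy-1,3-phenylene bis(2,2-dimethylpropanoate) | COc1c(OC(=O)C(C)(C)C)cc(Br)cc1OC(=O)C(C)(C)C | intermediate
6 | disodium 5-bromo-2-methoxybenzene-1,3-bis(olate) | COc1c([O-])cc(Br)cc1[O-].[Na+].[Na+] | intermediate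
7 | 5-bromo-2-methoxy-1,3-bis(methoxymethoxy)benzene | COCOc1cc(Br)cc(OCOC)c1OC | intermediate
8 | [2-bromo-5-methoxy-4,6-bis(methoxymethoxy)phenyl]lithium | [Li]c1c(Br)cc(OCOC)c(OC)c1OCOC | intermediate
9 | 1-[2-bromo-5-methoxy-4,6-bis(methoxymethoxy)phenyl]ethan-1-one | CC(=O)c1c(Br)cc(OCOC)c(OC)c1OCOC | intermediate
10 | 2,5-dimethoxybenzaldehyde | COc1ccc(OC)c(C=O)c1 | starting material
11 | 2,5-dimethoxyphenyl formate | COc1ccc(OC)c(OC=O)c1 | intermediate
12 | 2,5-dimethoxyphenol | COc1ccc(OC)c(O)c1 | intermediate
13 | 1,4-dimethoxy-2-(methoxymethoxy)benzene | COCOc1cc(OC)ccc1OC | intermediate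
14 | 1-bromo-2,5-dimethoxy-4-(methoxymethoxy)benzene | COCOc1cc(OC)c(Br)cc1OC | intermediate
15 | [2,5-dimethoxy-4-(methoxymethoxy)phenyl]lithium | [Li]c1cc(OC)c(OCOC)cc1OC | intermediate
16 | methyl 2,5-dimethoxy-4-(methoxymethoxy)benzoate | COCOc1cc(OC)c(C(=O)OC)cc1OC | intermediate
17 | 1-[2-bromo-5-methoxy-4,6-bis(methoxymethoxy)phenyl]-3-[2,5-dimethoxy-4-(methoxymethoxy)phenyl]propane-1,3-dione | COCOc1cc(Br)c(C(=O)CC(=O)c2cc(OC)c(OCOC)cc2OC)c(OCOC)c1OC | intermediate
18 | 2-[2,5-dimethoxy-4-(methoxymethoxy)phenyl]-6-methoxy-5,7-bis(methoxymethoxy)-4H-chromen-4-one | COCOc1cc2oc(-c3cc(OC)c(OCOC)cc3OC)cc(=O)c2c(OCOC)c1OC | intermediate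
19 | 5,7-dihydroxy-2-(4-hydroxy-2,5-dimethoxyphenyl)-6-methoxy-4H-chromen-4-one | COc1cc(-c2cc(=O)c3c(O)c(OC)c(O)cc3o2)c(OC)cc1O | target

## Step count and risks

Total: 11 steps. Longest linear sequence: 7 steps (steps 1–4 and 9–11, or steps 5–8 and 9–11).

**Step 10 (key step).** The most likely failure is slow oxidative addition at the electron-rich, ortho-acyl C8a–Br bond. Hydrodebromination and retro-Claisen cleavage of the diketonate by adventitious hydroxide at 100 °C could then overtake ring closure, and the substrate diketonate may tie up copper as an unreactive bis-chelate. The fallback changes the metal and the mechanism. It sets out from 17 and returns at 18: Pd2(dba)3 with DPEphos or t-BuXPhos and Cs2CO3 in toluene at 100 °C. Zerovalent palladium adds to electron-rich aryl bromides far more readily than monovalent copper, and C–O reductive elimination from the divalent palladium aryl enolate is the known palladium route from o-haloaryl ketones to oxygen heterocycles. No new compound arises (F0).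

**Step 4.** Two processes threaten it: loss of LiBr from aryllithium 8 (aryne formation) if acyl transfer to the hindered carbanion is slow and the mixture is warmed, and proton transfer from the methyl group of the amide to 8, which returns 7. The fallback sets out from 7 and returns at 9. Aryllithium 8 is quenched at −78 °C with acetaldehyde, which adds to hindered aryllithiums fast, to give racemic 1-[2-bromo-5-methoxy-4,6-bis(methoxymethoxy)phenyl]ethan-1-ol F1. This is oxidised with Dess–Martin periodinane (NaHCO3, CH2Cl2) to 9.

**Step 9.** Acylation by the electron-rich, ortho-methoxy ester 16 may be slow, so that the enolate of 9 is lost to proton exchange and the product suffers alkoxide-induced retro-Claisen cleavage on long heating. The fallback joins the fragments at the aldehyde oxidation level; it sets out from 14 and 9 and returns at 17. Aryllithium 15 (from 14) is formylated with DMF to 2,5-dimethoxy-4-(methoxymethoxy)benzaldehyde F2. Ketone 9 is converted with LiN(i-Pr)2 in THF at −78 °C into lithium 1-[2-bromo-5-methoxy-4,6-bis(methoxymethoxy)phenyl]ethen-1-olate F3, which adds to F2 to give the racemic aldol 1-[2-bromo-5-methoxy-4,6-bis(methoxymethoxy)phenyl]-3-[2,5-dimethoxy-4-(methoxymethoxy)phenyl]-3-hydroxypropan-1-one F4. Dess–Martin oxidation of F4 gives 17.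

**Step 8.** A second addition of aryllithium 15 to the newly formed ester (diaryl ketone formation), or butylation of 15 by 1-bromobutane if the temperature rises, would erode the ester. The fallback avoids the organolithium; it sets out from 14 and returns at 16: palladium-catalysed methoxycarbonylation with Pd(OAc)2, Xantphos, CO (1 atm), MeOH and Et3N at 70 °C. No new compound arises (F0).

## Further compounds

F0 | step 10 | none | none
F1 | step 4 | 1-[2-bromo-5-methoxy-4,6-bis(methoxymethoxy)phenyl]ethan-1-ol (racemic) | CC(O)c1c(Br)cc(OCOC)c(OC)c1OCOC
F2 | step 9 | 2,5-dimethoxy-4-(methoxymethoxy)benzaldehyde | COCOc1cc(OC)c(C=O)cc1OC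
F3 | step 9 | lithium 1-[2-bromo-5-methoxy-4,6-bis(methoxymethoxy)phenyl]ethen-1-olate | [Li]OC(=C)c1c(Br)cc(OCOC)c(OC)c1OCOC
F4 | step 9 | 1-[2-bromo-5-methoxy-4,6-bis(methoxymethoxy)phenyl]-3-[2,5-dimethoxy-4-(methoxymethoxy)phenyl]-3-hydroxypropan-1-one (racemic) | COCOc1cc(Br)c(C(=O)CC(O)c2cc(OC)c(OCOC)cc2OC)c(OCOC)c1OC
F0 | step 8 | none | none
A1 | alternative 1 | methyl 6-hydroxy-2,3-dimethoxy-4-(propan-2-yloxy)benzoate | COC(=O)c1c(O)cc(OC(C)C)c(OC)c1OC
A2 | alternative 1 | methyl (2Z)-3-methoxy-3-[1-methoxy-4-oxo-2-(propan-2-yloxy)cyclobut-2-en-1-yl]prop-2-enoate (racemic) | COC(=O)/C=C(\OC)C1(OC)C(OC(C)C)=CC1=O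
A3 | alternative 2 | 3-[4,6-bis(benzyloxy)-5-methoxy-2-(methoxymethoxy)phenyl]-5-[4-(benzyloxy)-2,5-dimethoxyphenyl]-1,2-oxazole | COCOc1cc(OCc2ccccc2)c(OC)c(OCc2ccccc2)c1-c1cc(-c2cc(OC)c(OCc3ccccc3)cc2OC)on1
A4 | alternative 2 | (E)-4,6-bis(benzyloxy)-5-methoxy-2-(methoxymethoxy)benzaldehyde oxime | O/N=C/c1c(OCOC)cc(OCc2ccccc2)c(OC)c1OCc1ccccc1
A5 | alternative 2 | 1-(benzyloxy)-4-ethynyl-2,5-dimethoxybenzene | C#Cc1cc(OC)c(OCc2ccccc2)cc1OC
A6 | alternative 3 | 2-[4-(benzyloxy)-2,5-dimethoxyphenyl]-5,7-dihydroxy-6-methoxy-4H-chromen-4-one | COc1cc(-c2cc(=O)c3c(O)c(OC)c(O)cc3o2)c(OC)cc1OCc1ccccc1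
A7 | alternative 3 | methyl 4-{6-[4-(benzyloxy)-2,5-dimethoxyphenyl]-4-oxo-4H-pyran-2-yl}-2-methoxy-3-oxobutanoate (racemic) | COC(=O)C(OC)C(=O)Cc1cc(=O)cc(-c2cc(OC)c(OCc3ccccc3)cc2OC)o1
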